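If G can react with Z or with D, the D left at the end shows how the two steps shared G.

    G + Z → 2 Z (k1 = 26 M⁻¹ s⁻¹)
    G + D → G.D (k2 = 1.3 M⁻¹ s⁻¹)
    2 G → G2 (k3 = 0.014 M⁻¹ s⁻¹)
    G → Z (k4 = 0.0014 s⁻¹)

all flasks: G 0.70 M; Z 0.0140 M; D 0.0700 M
- autumn: time 30 s
- spring: time 90 s

- a species is counted by the G in it: one G2 counts as two
- a doubled species enters its step squared and goes two at a time
- run time (autumn): 30 s

- which of these there is most of at the end, counted by the G in it, autumn (G / Z)
- which of these there is most of at the end, counted by the G in it, spring (G / Z)
- the largest of these amounts at the end, in percent of the G charged, autumn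
- the largest of these amounts at the end, in percent of the G charged, spring

Minutes of the meeting on autumn and spring.

The chair asked what to reckon first. I proposed the balance of D, charged at 0.0700 M and so less than G at 0.70 M. I said that [D] falls at 1.3 M⁻¹ s⁻¹ times [G][D], while [Z] rises at 26 M⁻¹ s⁻¹ times [G][Z]. I set the step G → Z aside, since at the start it runs at 0.0014 s⁻¹ per G against 0.364 s⁻¹ for the step through Z.

Dividing one balance by the other removes [G] and time. Then ln[D] falls by 0.0500 for each unit that ln[Z] rises. That ratio of rate constants is the selectivity factor.

I took [Z] at the end as seed plus G, 0.714 M, and got 82.2%. I called this the survival of D: end [D] over charged [D], equal to start [Z] over end [Z], raised to the selectivity factor.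

G.D then takes 0.0125 M. So I put Z at 100.2% of the G charged, with G2 not counted. That figure counts the seed of 0.0140 M too. I added that the half-life of G by the step through Z is 1.9 s at the autumn charge, far shorter than the run, so I expected the same end in both flasks.

The forecast was then read: Z in autumn and Z in spring, at 99.9% and 99.9%, each within 99.5% to 100.3%. Its ground was that “G is gone in well under a couple of seconds”. My figure stood 0.30 percentage points above it.

The simulation gives Z at 99.9% in autumn and Z at 99.9% in spring, as forecast. In autumn G2 holds 0.319% of the G charged, about the gap between my figure and the result. Survival has no time in it. In spring D stands at 82.3% of its charge, against the 82.2% reckoned, and in autumn at 82.3%. So the longer spring run ends with the D of the autumn run.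

Take autumn with Z charged at 0.056 M. Survival there gives 87.8%. The flask gives D at 88% of its charge, with Z at 107% of the G charged.

The constants belong to no real substance; the rest is arithmetic.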